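**Retrosynthetic overview**

- Feature: the benzene ring reads C(hexanoyl)–C(OMe)–CH–C(OH)–C(CH2-dienone)–C(OH). These six carbons map one to one onto C3, C4, C5 and C6 of a 3-hexanoyl-4-methoxypyran-2-one, the first CH2 of an ethylene tether on C6, and the lactone carbon C2. The arene is therefore a constitutional isomer of a pyranone.
- Key disconnection: the aromatic bond between the bridge-bearing carbon and the C–OH next to the hexanoyl carbon, made last by methoxide opening of the lactone and Claisen reclosure.
- The pyranone precursor 16 is cut between the tether and the dienone ring: conjugate addition of the (R)-acylfilicinic acid analogue 15 to the 6-vinylpyranone 9.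
- 9 comes from lactone 1 (chain extension through its dianion, 3-hexanoylation, O-methylation, sulfoxide elimination); 15 from 2-methylphloroglucinol (C-butanoylation, dearomatising C-prenylation, resolution).
- Ring order: pyranone ring purchased, dienone ring by dearomatisation, benzene ring formed last.

Key step: step 9

Assumption: the descriptor R for 15 to 18 refers to the enol tautomer written in the SMILES, and the enantiomer taken on in step 7 is to be assigned by ECD or by anomalous-dispersion X-ray analysis of a salt with an enantiopure amine.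

**Route**

Step 1
Reactants: 1 4-hydroxy-6-methyl-2H-pyran-2-one; 2 chloromethyl phenyl sulfide
Product: 3 4-hydroxy-6-[2-(phenylsulfanyl)ethyl]-2H-pyran-2-one
Conditions: LiN(iPr)2 (2.2 equiv), THF/DMPU, −78 °C; 2, n-Bu4NI (0.1 equiv), −78 to 0 °C; 1 M HCl
Reagents that add atoms: none
Why: The second equivalent of amide base deprotonates the 6-methyl group of the lithium 4-oxide, and this O,C-dianion is alkylated at its exocyclic carbon by the reactive α-chloro sulfide (γ-alkylation of a β-dicarbonyl-type dianion, SN2), adding the carbon that later becomes the bridge CH2.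

Step 2
Reactants: 3 4-hydroxy-6-[2-(phenylsulfanyl)ethyl]-2H-pyran-2-one; 4 hexanoic acid
Product: 6 3-hexanoyl-4-hydroxy-6-[2-(phenylsulfanyl)ethyl]-2H-pyran-2-one, via enol ester 5 (not isolated)
Conditions: DCC (1.2 equiv), DMAP (0.3 equiv), toluene, rt then 100 °C
Reagents that add atoms: none
Why: Steglich esterification of the enolic 4-hydroxyl gives the enol hexanoate, and DMAP then carries the acyl group from oxygen to C3 (Fries-type O-to-C acyl shift through an acylpyridinium and pyranone enolate pair), the usual way to 3-acyl derivatives of this lactone.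

Step 3
Reactants: 6 3-hexanoyl-4-hydroxy-6-[2-(phenylsulfanyl)ethyl]-2H-pyran-2-one
Product: 7 3-hexanoyl-4-methoxy-6-[2-(phenylsulfanyl)ethyl]-2H-pyran-2-one
Conditions: Me2SO4 (1.5 equiv), K2CO3, acetone, 56 °C
Reagents that add atoms: dimethyl sulfate, COS(=O)(=O)OC
Why: Williamson-type O-methylation of the potassium enolate at the ring 4-oxygen by the hard sulfate electrophile, as known for 3-acetyl-4-hydroxy-6-methylpyran-2-one, while the much less nucleophilic aryl thioether stays untouched.

Step 4
Reactants: 7 3-hexanoyl-4-methoxy-6-[2-(phenylsulfanyl)ethyl]-2H-pyran-2-one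
Product: 9 6-ethenyl-3-hexanoyl-4-methoxy-2H-pyran-2-one, via sulfoxide 8 (not isolated)
Conditions: mCPBA (1.0 equiv), CH2Cl2, −78 to −20 °C; then toluene, BHT (cat.), 90 °C
Reagents that add atoms: mCPBA, OOC(=O)c1cccc(Cl)c1 (its oxygen sits on sulfur in 8 and leaves with the sulfenic acid; no atom of it remains in 9)
Why: Sulfide-to-sulfoxide oxidation with one equivalent of peracid followed by thermal syn-elimination of benzenesulfenic acid, which can only take a hydrogen from the pyranone-bound CH2 and is eased by the acidity of that position and the conjugation gained.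

Step 5
Reactants: 10 2-methylbenzene-1,3,5-triol; 11 butanoyl chloride
Product: 12 1-(2,4,6-trihydroxy-3-methylphenyl)butan-1-one
Conditions: AlCl3 (3.5 equiv), PhNO2/CH2Cl2, 0 °C to rt; aq. HCl
Reagents that add atoms: none
Why: Friedel–Crafts C-acylation of the electron-rich triol at one of its two equivalent free ring positions, the first acyl group deactivating the ring against a second acylation.

Step 6
Reactants: 12 1-(2,4,6-trihydroxy-3-methylphenyl)butan-1-one; 13 1-bromo-3-methylbut-2-ene
Product: 14 rac-2-butanoyl-3,5-dihydroxy-4-methyl-4-(3-methylbut-2-en-1-yl)cyclohexa-2,5-dien-1-one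
Conditions: NaOMe (2.1 equiv), MeOH, 0 °C, slow addition of 13; acidify, extract product into aq. NaHCO3
Reagents that add atoms: none
Why: Alkylative dearomatisation, in which the phenolate dianion reacts at carbon in methanol and attack at the methyl-bearing carbon (the more electron-rich site, as in the C-methylation of C-methyl acylphloroglucinols to acylfilicinic acids) creates the quaternary centre as a racemate; the strongly acidic trione is separated through its bicarbonate solubility from the phenolic isomer prenylated at the free CH.

Step 7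
Reactants: 14 rac-2-butanoyl-3,5-dihydroxy-4-methyl-4-(3-methylbut-2-en-1-yl)cyclohexa-2,5-dien-1-one
Product: 15 (4R)-2-butanoyl-3,5-dihydroxy-4-methyl-4-(3-methylbut-2-en-1-yl)cyclohexa-2,5-dien-1-one
Conditions: preparative chiral SFC, amylose tris(3,5-dimethylphenylcarbamate) phase, CO2/MeOH (0.1% HCO2H)
Reagents that add atoms: none
Why: Chromatographic resolution on a chiral stationary phase selects the R enantiomer; the quaternary centre carries no hydrogen and its two ring neighbours are kept different by the butanoyl group, so enol tautomerism cannot racemise it.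

Step 8
Reactants: 9 6-ethenyl-3-hexanoyl-4-methoxy-2H-pyran-2-one; 15 (4R)-2-butanoyl-3,5-dihydroxy-4-methyl-4-(3-methylbut-2-en-1-yl)cyclohexa-2,5-dien-1-one
Product: 16 (4R)-2-butanoyl-6-[2-(3-hexanoyl-4-methoxy-2-oxo-2H-pyran-6-yl)ethyl]-3,5-dihydroxy-4-methyl-4-(3-methylbut-2-en-1-yl)cyclohexa-2,5-dien-1-one
Conditions: iPr2NEt (0.2 equiv), MeCN, 50 °C
Reagents that add atoms: none
Why: Vinylogous Michael addition, in which the amine-generated enolate of the acidic trione adds through its only free ring carbon (C6) to the terminal CH2 of the vinyl group at the remote end of the trienyl lactone and acyl system, the pyranone-stabilised carbanion then being protonated by further 15; no stereocentre is formed or touched.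

Step 9
Reactants: 16 (4R)-2-butanoyl-6-[2-(3-hexanoyl-4-methoxy-2-oxo-2H-pyran-6-yl)ethyl]-3,5-dihydroxy-4-methyl-4-(3-methylbut-2-en-1-yl)cyclohexa-2,5-dien-1-one
Product: 18 (4R)-2-butanoyl-6-[(3-hexanoyl-2,6-dihydroxy-4-methoxyphenyl)methyl]-3,5-dihydroxy-4-methyl-4-(3-methylbut-2-en-1-yl)cyclohexa-2,5-dien-1-one, via ring-opened keto ester 17 (not isolated)
Conditions: Mg(OMe)2 (8 equiv), MeOH, 65 to 100 °C (sealed tube); then 1 M HCl, 0 °C
Reagents that add atoms: magnesium dimethoxide, C[O-].[Mg+2].[O-]C (its methoxide is built into 17 and expelled again on ring closure; no atom of it remains in 18)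
Why: Methoxide adds to the lactone carbonyl C2 and the ring opens to the magnesium enolate of methyl ester 17, with the ester still cis to the chain on the C3=C4 bond; deprotonation of the chain CH2 next to the unveiled C6 ketone lets that carbon attack the ester carbonyl, methoxide leaves and two enolisations give the benzene ring, in which the former lactone carbon is the C–OH beside the hexanoyl carbon and former C6 is the other C–OH. The closest known reactions are the methoxide-induced isomerisation of 4-methoxy-6-methylpyran-2-one to 5-methoxyresorcinol and the Mg(OMe)2 Claisen cyclisation of 3,5,7-triketo esters to acylphloroglucinols. The benzene ring closes in a 6-(enolendo)-exo-trig Claisen mode. No stereocentre is formed, and the quaternary centre of the dienone ring has no enolisable hydrogen and is carried through unchanged. The step needs Claisen attack on the ester to beat aldol attack of the same carbon on the hexanoyl carbonyl: the ester is placed syn to the nucleophile by the geometry inherited from the lactone, and in the magnesium chelate of the acylmalonate-type unit the hexanoyl oxygen carries the enolate charge, which lowers its electrophilicity. Excess base keeps the dienone unit as its magnesium dienolate, a poor leaving group, which guards against its β-elimination from the ring-opened enolate, and the methoxy group stays on C4 throughout, so its place on the arene is fixed by the precursor.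

**Compound list**

1 | 4-hydroxy-6-methyl-2H-pyran-2-one | CC1=CC(O)=CC(=O)O1 | starting material
2 | chloromethyl phenyl sulfide | ClCSc1ccccc1 | starting material
3 | 4-hydroxy-6-[2-(phenylsulfanyl)ethyl]-2H-pyran-2-one | OC1=CC(=O)OC(CCSc2ccccc2)=C1 | intermediate
4 | hexanoic acid | CCCCCC(=O)O | starting material
5 | 2-oxo-6-[2-(phenylsulfanyl)ethyl]-2H-pyran-4-yl hexanoate (enol ester, not isolated) | CCCCCC(=O)OC1=CC(=O)OC(CCSc2ccccc2)=C1 | intermediate
6 | 3-hexanoyl-4-hydroxy-6-[2-(phenylsulfanyl)ethyl]-2H-pyran-2-one | CCCCCC(=O)C1=C(O)C=C(CCSc2ccccc2)OC1=O | intermediate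
7 | 3-hexanoyl-4-methoxy-6-[2-(phenylsulfanyl)ethyl]-2H-pyran-2-one | CCCCCC(=O)C1=C(OC)C=C(CCSc2ccccc2)OC1=O | intermediate
8 | 3-hexanoyl-4-methoxy-6-[2-(phenylsulfinyl)ethyl]-2H-pyran-2-one (racemic at sulfur, not isolated) | CCCCCC(=O)C1=C(OC)C=C(CCS(=O)c2ccccc2)OC1=O | intermediate
9 | 6-ethenyl-3-hexanoyl-4-methoxy-2H-pyran-2-one | CCCCCC(=O)C1=C(OC)C=C(C=C)OC1=O | intermediate
10 | 2-methylbenzene-1,3,5-triol | Cc1c(O)cc(O)cc1O | starting material
11 | butanoyl chloride | CCCC(=O)Cl | starting material
12 | 1-(2,4,6-trihydroxy-3-methylphenyl)butan-1-one | CCCC(=O)c1c(O)cc(O)c(C)c1O | intermediate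
13 | 1-bromo-3-methylbut-2-ene | CC(C)=CCBr | starting material
14 | rac-2-butanoyl-3,5-dihydroxy-4-methyl-4-(3-methylbut-2-en-1-yl)cyclohexa-2,5-dien-1-one | O=C1C=C(O)C(C)(CC=C(C)C)C(O)=C1C(=O)CCC | intermediate
15 | (4R)-2-butanoyl-3,5-dihydroxy-4-methyl-4-(3-methylbut-2-en-1-yl)cyclohexa-2,5-dien-1-one | O=C1C=C(O)[C@@](C)(CC=C(C)C)C(O)=C1C(=O)CCC | intermediate
16 | (4R)-2-butanoyl-6-[2-(3-hexanoyl-4-methoxy-2-oxo-2H-pyran-6-yl)ethyl]-3,5-dihydroxy-4-methyl-4-(3-methylbut-2-en-1-yl)cyclohexa-2,5-dien-1-one | CCCCCC(=O)C1=C(OC)C=C(CCC2=C(O)[C@@](C)(CC=C(C)C)C(O)=C(C(=O)CCC)C2=O)OC1=O | intermediate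
17 | methyl (2E)-7-[(3R)-5-butanoyl-2,4-dihydroxy-3-methyl-3-(3-methylbut-2-en-1-yl)-6-oxocyclohexa-1,4-dien-1-yl]-2-hexanoyl-3-methoxy-5-oxohept-2-enoate (not isolated) | CCCCCC(=O)/C(C(=O)OC)=C(\OC)CC(=O)CCC1=C(O)[C@@](C)(CC=C(C)C)C(O)=C(C(=O)CCC)C1=O | intermediate
18 | (4R)-2-butanoyl-6-[(3-hexanoyl-2,6-dihydroxy-4-methoxyphenyl)methyl]-3,5-dihydroxy-4-methyl-4-(3-methylbut-2-en-1-yl)cyclohexa-2,5-dien-1-one | CCCCCC(=O)c1c(OC)cc(O)c(CC2=C(O)[C@@](C)(CC=C(C)C)C(O)=C(C(=O)CCC)C2=O)c1O | target

**Step count**

Total steps: 9. Longest linear sequence: 6 steps (steps 1, 2, 3, 4, 8, 9).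

**Steps most likely to fail**

Step 9. The chain carbon may close onto the hexanoyl carbonyl in an aldol sense instead of onto the ester, which would end in a benzoate isomer. The second deprotonation of the chain CH2 may also demand more heat than the molecule tolerates. Prolonged base may further detach the dienone unit by β-elimination or scramble the methylene bridge of the product.
Fallback, from 15 back to 18: the bridge is made by enone-methide coupling instead of arene construction. Compound 15 is treated with N,N-dimethylmethyleneiminium iodide in CH2Cl2 to give the Mannich base (4R)-2-butanoyl-6-[(dimethylamino)methyl]-3,5-dihydroxy-4-methyl-4-(3-methylbut-2-en-1-yl)cyclohexa-2,5-dien-1-one F1. Separately, hexanoic acid 4 and 5-methoxybenzene-1,3-diol are condensed with BF3·OEt2 at 80 °C, and the isomer 1-(2,4-dihydroxy-6-methoxyphenyl)hexan-1-one F2 is isolated. Heating F1 with F2 in dioxane at 80 °C should expel dimethylamine and generate the exocyclic enone methide of the dienone. This should be captured by F2 at its ring carbon between the two hydroxyls to give 18.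

Step 8. The highly stabilised trione enolate may add too slowly to the donor-substituted trienyl acceptor. Side processes would then be displacement of the 4-methoxy group by the carbon nucleophile and oligomerisation of the vinylpyranone.
Fallback, from 8 and 15 back to 16: the same C–C bond is made by reductive alkylation. Sulfoxide 8, taken before it is heated, is subjected to a Pummerer rearrangement (trifluoroacetic anhydride, 2,6-lutidine, CH2Cl2, 0 °C, then aqueous NaHCO3) to give 2-(3-hexanoyl-4-methoxy-2-oxo-2H-pyran-6-yl)acetaldehyde F3. A three-component reductive alkylation of 15 with F3, catalytic L-proline and diethyl 2,6-dimethyl-1,4-dihydropyridine-3,5-dicarboxylate in CH2Cl2 at rt follows. The Knoevenagel alkylidene is reduced in the flask by the dihydropyridine and should give 16.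

Step 6. The prenyl group may enter at the free ring CH to give the aromatic isomer, at oxygen, or twice.
Fallback, from 11 and 13 back to 14: the order of the two alkylations is reversed so that the small electrophile makes the quaternary centre. Benzene-1,3,5-triol is acylated with butanoyl chloride 11 and AlCl3 to 1-(2,4,6-trihydroxyphenyl)butan-1-one F4. Mono-C-prenylation with 1-bromo-3-methylbut-2-ene 13 in aqueous KOH at 0 °C gives 1-[2,4,6-trihydroxy-3-(3-methylbut-2-en-1-yl)phenyl]butan-1-one F5. Dearomatising C-methylation of F5 at the prenyl-bearing carbon with iodomethane (1.1 equiv) and NaOMe in MeOH then gives 14, purified by bicarbonate extraction.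

**Further compounds**

F1 | step 9 | (4R)-2-butanoyl-6-[(dimethylamino)methyl]-3,5-dihydroxy-4-methyl-4-(3-methylbut-2-en-1-yl)cyclohexa-2,5-dien-1-one | CN(C)CC1=C(O)[C@@](C)(CC=C(C)C)C(O)=C(C(=O)CCC)C1=O
F2 | step 9 | 1-(2,4-dihydroxy-6-methoxyphenyl)hexan-1-one | CCCCCC(=O)c1c(O)cc(O)cc1OC
F3 | step 8 | 2-(3-hexanoyl-4-methoxy-2-oxo-2H-pyran-6-yl)acetaldehyde | CCCCCC(=O)C1=C(OC)C=C(CC=O)OC1=O
F4 | step 6 | 1-(2,4,6-trihydroxyphenyl)butan-1-one | CCCC(=O)c1c(O)cc(O)cc1O
F5 | step 6 | 1-[2,4,6-trihydroxy-3-(3-methylbut-2-en-1-yl)phenyl]butan-1-one | CCCC(=O)c1c(O)cc(O)c(CC=C(C)C)c1O
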